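The route rests on disconnecting the two rings that meet at the C4a–C9a bond: the indoline ring (N9, C8a, C4b, C4a, C9a) and the dihydrofuran ring (O, C4a, C9a, C4', C5'). Because C4a carries the ether oxygen while C9a carries N9 and the ortho carbon C4' of the same 7'-methoxyindole ring, one acid-catalysed cascade on the phenylhydrazone of a racemic 4-aryloxypiperidin-3-one (N-Cbz, indole N-tosyl) forms C4a–C4b, N9–C9a and C4'–C9a, sets both quaternary centres, and converges both enantiomers of the ketone on one product under a chiral phosphoric acid. Short, conventional chemistry builds the ketone and finishes the target.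

Key step: step 7

Remark 1: Locants follow β-carboline numbering (C1, N2, C3, C4, C4a, C4b, C5–C8, C8a, N9, C9a) for the hexahydropyrido[3,4-b]indole part and primed indole numbering (N1'–C7a') for the methoxyindole; the target is (4aS,9aR). "Pentacycle" means this hexahydro-β-carboline whose C4a–O and C9a–C4' bonds to a 7'-methoxyindol-5'-yloxy unit close a cis-fused dihydrofuran ring.
Remark 2: The piperidine nitrogen is carried as a benzyl carbamate because the racemic epoxide 6 is a catalogue compound; the carbamate carbon becomes the N-methyl carbon in step 9.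
Remark 3: The sense of induction of the chiral acid in step 7 cannot be predicted; the antipode that gives the 4aS series is to be fixed by a test run.

Step 1
Reactants: 1 3-methoxy-4-nitrophenol
Product: 2 4-(benzyloxy)-2-methoxy-1-nitrobenzene
Conditions: BnBr, K2CO3, DMF, 23 °C
Reagents that add atoms: benzyl bromide, BrCc1ccccc1
Why: Williamson ether synthesis, in which the acidic nitrophenoxide displaces bromide from the benzylic halide by SN2 and so masks the O–H that would otherwise consume the Grignard reagent of step 2.

Step 2
Reactants: 2 4-(benzyloxy)-2-methoxy-1-nitrobenzene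
Product: 3 5-(benzyloxy)-7-methoxy-1H-indole
Conditions: CH2=CHMgBr (3.5 equiv), THF, −40 °C; aq. NH4Cl
Reagents that add atoms: vinylmagnesium bromide, C=C[Mg]Br
Why: Bartoli indole synthesis, in which the ortho-methoxy nitroarene is taken through the nitrosoarene and the [3,3] shift of an N-aryl-O-vinylhydroxylamine, the ortho methoxy group steering the shift to the free ortho carbon so that it ends at C7 and the benzyloxy group at C5.

Step 3
Reactants: 3 5-(benzyloxy)-7-methoxy-1H-indole
Product: 4 5-(benzyloxy)-7-methoxy-1-tosyl-1H-indole
Conditions: NaH, DMF, 0 °C; TsCl, 0 → 23 °C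
Reagents that add atoms: p-toluenesulfonyl chloride, Cc1ccc(cc1)S(Cl)(=O)=O
Why: N-sulfonylation of the indolyl sodium salt installs a group that survives hydrogenolysis, base and acid, lowers the nucleophilicity of C2' and C3' for step 7 and turns the neighbouring C7' methoxy group toward C6'.

Step 4
Reactants: 4 5-(benzyloxy)-7-methoxy-1-tosyl-1H-indole
Product: 5 7-methoxy-1-tosyl-1H-indol-5-ol
Conditions: H2 (1 atm), Pd/C, EtOAc/EtOH, 23 °C
Reagents that add atoms: none
Why: Catalytic hydrogenolysis of the benzyl aryl ether frees the C5 phenol while the N-sulfonyl indole and the methyl ether are inert under these conditions.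

Step 5
Reactants: 5 7-methoxy-1-tosyl-1H-indol-5-ol; 6 benzyl 7-oxa-3-azabicyclo[4.1.0]heptane-3-carboxylate (racemic)
Product: 7 benzyl trans-3-hydroxy-4-[(7-methoxy-1-tosylindol-5-yl)oxy]piperidine-1-carboxylate (racemic)
Conditions: Cs2CO3 (20 mol%), DMF, 80 °C
Reagents that add atoms: none
Why: Base-catalysed SN2 opening of the epoxide by the phenoxide should occur at C4, remote from the electron-withdrawing carbamate nitrogen and in the trans-diaxial (Fürst–Plattner) sense, giving the trans 4-aryloxy-3-ol, whose relative configuration is immaterial because step 6 removes the carbinol centre and step 7 erases the other.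

Step 6
Reactants: 7 benzyl trans-3-hydroxy-4-[(7-methoxy-1-tosylindol-5-yl)oxy]piperidine-1-carboxylate (racemic)
Product: 8 benzyl 4-[(7-methoxy-1-tosylindol-5-yl)oxy]-3-oxopiperidine-1-carboxylate (racemic)
Conditions: Dess–Martin periodinane, CH2Cl2, 0 → 23 °C
Reagents that add atoms: none
Why: Dess–Martin oxidation of the secondary alcohol under near-neutral conditions should give the α-aryloxy ketone without touching the sulfonamide, the carbamate or the electron-rich ether ring.

Step 7
Reactants: 8 benzyl 4-[(7-methoxy-1-tosylindol-5-yl)oxy]-3-oxopiperidine-1-carboxylate (racemic); 9 phenylhydrazine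
Product: 12 (4aS,9aR)-N2-benzyloxycarbonyl-N1'-tosyl pentacycle (C3' unsubstituted), via phenylhydrazone 10 (not isolated), via 4a-aryloxy-3H-indole 11 (not isolated)
Conditions: 9 (1.05 equiv), 4 Å MS, toluene, 23 °C; then STRIP (spirobiindane-derived chiral phosphoric acid, 10 mol%, enantiomer chosen for the 4aS series), Amberlite CG50, toluene, 50 °C
Reagents that add atoms: none
Why: Proposed new method: condensation gives hydrazone 10, whose acid-bound ene-hydrazine (C4a=C9a, the former C4a–H stereocentre erased) undergoes a [3,3] shift that forges C4a–C4b, after which the aniline nitrogen closes on the C9a iminium carbon and ammonia is lost to give 3H-indole 11, which cannot aromatise and is therefore protonated and attacked at C9a by C4' of the pendant aryl ether. The closest known chemistry is the interrupted Fischer indolization in which a 3H-indolium ion is captured by a tethered oxygen or nitrogen nucleophile, the chiral-phosphoric-acid-catalysed Fischer indolization run beside an ammonia-scavenging cation exchanger, and the acid-mediated closure of α-aryloxy ketones onto their carbonyl carbon; an arene as the trap for a 4a-aryloxy-3H-indolium ion is the untested element. The indoline ring closes by 5-exo-trig attack of N9 on the C9a iminium carbon and the dihydrofuran ring by 5-exo-trig aza-Friedel–Crafts attack of C4' on C9a=N9. C4a is set by the chiral phosphate that is ion-paired and hydrogen-bonded to the ene-hydrazinium ion and selects the face of the [3,3] shift (catalyst control, so both enantiomers of 8 should converge), and C9a is set by the substrate because the O–C5'–C4' tether can reach C9a only from the face that the oxygen occupies on C4a, which enforces the cis ring fusion. The step needs tautomerisation toward C4a and not C1, which the more substituted, oxygen-stabilised ene-hydrazine and the more acidic α-aryloxy C–H should favour. It also needs closure through C4' and not C6': C4' is para to the methoxy group and at the α-type position of the 5-oxyindole, while the N1' tosyl group turns the C7' methoxy methyl toward C6' and keeps C3' from competing.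

Step 8
Reactants: 12 (4aS,9aR)-N2-benzyloxycarbonyl-N1'-tosyl pentacycle (C3' unsubstituted)
Product: 13 (4aS,9aR)-N2-benzyloxycarbonyl pentacycle with free N1'–H
Conditions: Mg turnings (10 equiv), MeOH, ultrasound, 23 °C
Reagents that add atoms: none
Why: Reductive N–S cleavage of an N-sulfonyl indole by magnesium in methanol (electron transfer to the arenesulfonyl group) should release the indole N–H as toluenesulfinate leaves, while the carbamate, the aryl ethers and the two quaternary centres are inert.

Step 9
Reactants: 13 (4aS,9aR)-N2-benzyloxycarbonyl pentacycle with free N1'–H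
Product: 14 (4aS,9aR)-N2-methyl pentacycle with free N1'–H (C3' unsubstituted)
Conditions: LiAlH4 (6 equiv), THF, 0 °C → reflux; H2O, aq. NaOH work-up
Reagents that add atoms: none
Why: LiAlH4 reduction of a carbamate to an N-methyl amine (hydride addition, loss of benzyloxide, reduction of the formamide through its iminium ion) should proceed with the two N–H groups merely deprotonated and with no stereocentre able to epimerise.

Step 10
Reactants: 14 (4aS,9aR)-N2-methyl pentacycle with free N1'–H (C3' unsubstituted)
Product: 15 (4aS,9aR)-N2-methyl-3'-(dimethylaminomethyl) pentacycle (target)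
Conditions: CH2=NMe2+ I− (1.2 equiv), CH2Cl2/MeCN, 0 → 23 °C; aq. NaOH work-up
Reagents that add atoms: N,N-dimethylmethyleneiminium iodide, C=[N+](C)C.[I-]
Why: Mannich reaction (gramine synthesis) with a preformed iminium salt should occur at C3', the most nucleophilic carbon of the free, doubly oxygenated indole, since the small electrophile tolerates the peri substituent at C4', N2 is tertiary, and any aminal formed at the hindered N9 or at N1' reverts on aqueous work-up.

Compound list
1 | 3-methoxy-4-nitrophenol | COc1cc(O)ccc1[N+](=O)[O-] | starting material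
2 | 4-(benzyloxy)-2-methoxy-1-nitrobenzene | COc1cc(OCc2ccccc2)ccc1[N+](=O)[O-] | intermediate
3 | 5-(benzyloxy)-7-methoxy-1H-indole | COc1cc(OCc2ccccc2)cc2cc[nH]c12 | intermediate
4 | 5-(benzyloxy)-7-methoxy-1-tosyl-1H-indole | COc1cc(OCc2ccccc2)cc2ccn(S(=O)(=O)c3ccc(C)cc3)c12 | intermediate
5 | 7-methoxy-1-tosyl-1H-indol-5-ol | COc1cc(O)cc2ccn(S(=O)(=O)c3ccc(C)cc3)c12 | intermediate
6 | benzyl 7-oxa-3-azabicyclo[4.1.0]heptane-3-carboxylate (racemic cis-epoxide, one enantiomer drawn) | O=C(OCc1ccccc1)N1CC[C@@H]2O[C@@H]2C1 | starting material
7 | benzyl trans-3-hydroxy-4-[(7-methoxy-1-tosylindol-5-yl)oxy]piperidine-1-carboxylate (racemic, one enantiomer drawn) | O=C(OCc1ccccc1)N1CC[C@H](Oc2cc(OC)c3c(ccn3S(=O)(=O)c3ccc(C)cc3)c2)[C@@H](O)C1 | intermediate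
8 | benzyl 4-[(7-methoxy-1-tosylindol-5-yl)oxy]-3-oxopiperidine-1-carboxylate (racemic) | O=C(OCc1ccccc1)N1CCC(Oc2cc(OC)c3c(ccn3S(=O)(=O)c3ccc(C)cc3)c2)C(=O)C1 | intermediate
9 | phenylhydrazine | NNc1ccccc1 | starting material
10 | benzyl 4-[(7-methoxy-1-tosylindol-5-yl)oxy]-3-(2-phenylhydrazinylidene)piperidine-1-carboxylate (racemic, C=N geometry not defined) | O=C(OCc1ccccc1)N1CCC(Oc2cc(OC)c3c(ccn3S(=O)(=O)c3ccc(C)cc3)c2)C(=NNc2ccccc2)C1 | intermediate (not isolated)
11 | benzyl (4aS)-4a-[(7-methoxy-1-tosylindol-5-yl)oxy]-1,3,4,4a-tetrahydro-2H-pyrido[3,4-b]indole-2-carboxylate (3H-indole, C9a=N9) | O=C(OCc1ccccc1)N1CC[C@]2(Oc3cc(OC)c4c(ccn4S(=O)(=O)c4ccc(C)cc4)c3)c3ccccc3N=C2C1 | intermediate (not isolated)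
12 | (4aS,9aR)-N2-benzyloxycarbonyl-N1'-tosyl pentacycle (C3' unsubstituted) | COc1cc2c(c3ccn(S(=O)(=O)c4ccc(C)cc4)c13)[C@@]13CN(C(=O)OCc4ccccc4)CC[C@]1(O2)c1ccccc1N3 | intermediate
13 | (4aS,9aR)-N2-benzyloxycarbonyl pentacycle with free N1'–H | COc1cc2c(c3cc[nH]c13)[C@@]13CN(C(=O)OCc4ccccc4)CC[C@]1(O2)c1ccccc1N3 | intermediate
14 | (4aS,9aR)-N2-methyl pentacycle with free N1'–H (C3' unsubstituted) | COc1cc2c(c3cc[nH]c13)[C@@]13CN(C)CC[C@]1(O2)c1ccccc1N3 | intermediate
15 | (4aS,9aR)-N2-methyl-3'-(dimethylaminomethyl) pentacycle | COc1cc2c(c3c(CN(C)C)c[nH]c13)[C@@]13CN(C)CC[C@]1(O2)c1ccccc1N3 | target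

Total step count: 10. Longest linear sequence: 10 steps (1 → 15); 6 and 9 are purchased.

Steps most likely to fail

Step 7 (the step that bears the label). The hydrazone may tautomerise toward C1, so that the [3,3] shift runs on the nitrogen side and ends in an aromatic indole. The chiral acid may discriminate the two faces of the ene-hydrazine poorly. Closure may go through C6', or be slow enough for a 1,2-shift of the 3H-indolium ion to compete. Ammonia may inhibit the catalyst. The fallback uses known chemistry only, sets out from 5 and comes back at 12. Phenol 5 would be brominated ortho to the hydroxyl group at C4 (NBS, MeCN, −20 °C) to give 4-bromo-7-methoxy-1-tosyl-1H-indol-5-ol F1. In parallel, tryptamine would be acylated (benzyl chloroformate, Et3N, CH2Cl2) to benzyl [2-(1H-indol-3-yl)ethyl]carbamate F2, which would be borylated at the indole 2-position ([Ir(OMe)(cod)]2, 4,4'-di-tert-butyl-2,2'-bipyridine, B2pin2, THF, 60 °C) to the 2-pinacolboronate F3. Suzuki–Miyaura coupling of the two (Pd(OAc)2, SPhos, K3PO4, dioxane/H2O, 80 °C) should give the 2-aryltryptamine carbamate F4, in which C9a already carries C4'. Paraformaldehyde and CF3CO2H in CH2Cl2 would then generate the N-acyliminium ion. Its Pictet–Spengler-type cyclisation onto the 2-substituted indole (ipso attack at the indole 3-position, then 1,2-shift of the new methylene carbon to C9a) leaves a benzylic cation at C4a that only the neighbouring phenol oxygen can capture, giving the racemic cis-fused pentacycle F5. Separation of its enantiomers by preparative chromatography on a chiral stationary phase returns to the route at 12.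

Step 5. The phenoxide may attack C3 as well as C4 of the epoxide, and at 80 °C it may also take the tosyl group from the indole nitrogen of a second molecule. The fallback forms the C4–O bond at the ketone oxidation level; it sets out from 5 and comes back at 8. Purchased benzyl 3-oxopiperidine-1-carboxylate would be deprotonated kinetically at C4 and silylated (LiN(SiMe3)2, Me3SiCl, THF, −78 °C) to benzyl 3-(trimethylsilyloxy)-5,6-dihydropyridine-1(2H)-carboxylate F6, then brominated (NBS, THF, 0 °C) to racemic benzyl 4-bromo-3-oxopiperidine-1-carboxylate F7. Alkylation of phenol 5 with this α-bromo ketone (K2CO3, acetone, 23 °C, Williamson etherification) should give ketone 8 directly.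

Step 10. C-aminomethylation at the peri-hindered C3' may be slow, so that N-aminomethylation at N9 or N1' persists, or the gramine product may lose dimethylamine and alkylate a second indole. The fallback separates C–C bond formation from amine introduction; it sets out from 14 and comes back at 15. Amine 14 would be formylated at C3' under Vilsmeier–Haack conditions (POCl3, DMF, 0 → 40 °C; aq. NaOH, which also returns any N9 formamidinium ion to N9–H) to the (4aS,9aR)-N2-methyl pentacycle 3'-carbaldehyde F8. Reductive amination (Me2NH, Ti(OiPr)4, THF; then NaBH4, MeOH) would give target 15.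

Further compounds
F1 | step 7 | 4-bromo-7-methoxy-1-tosyl-1H-indol-5-ol | COc1cc(O)c(Br)c2ccn(S(=O)(=O)c3ccc(C)cc3)c12
F2 | step 7 | benzyl [2-(1H-indol-3-yl)ethyl]carbamate | O=C(OCc1ccccc1)NCCc1c[nH]c2ccccc12
F3 | step 7 | benzyl {2-[2-(4,4,5,5-tetramethyl-1,3,2-dioxaborolan-2-yl)-1H-indol-3-yl]ethyl}carbamate | O=C(OCc1ccccc1)NCCc1c(B2OC(C)(C)C(C)(C)O2)[nH]c2ccccc12
F4 | step 7 | benzyl {2-[2-(5-hydroxy-7-methoxy-1-tosyl-1H-indol-4-yl)-1H-indol-3-yl]ethyl}carbamate | COc1cc(O)c(-c2[nH]c3ccccc3c2CCNC(=O)OCc2ccccc2)c2ccn(S(=O)(=O)c3ccc(C)cc3)c12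
F5 | step 7 | racemic cis-fused N2-benzyloxycarbonyl-N1'-tosyl pentacycle (both enantiomers written) | COc1cc2c(c3ccn(S(=O)(=O)c4ccc(C)cc4)c13)[C@@]13CN(C(=O)OCc4ccccc4)CC[C@]1(O2)c1ccccc1N3.COc1cc2c(c3ccn(S(=O)(=O)c4ccc(C)cc4)c13)[C@]13CN(C(=O)OCc4ccccc4)CC[C@@]1(O2)c1ccccc1N3
F6 | step 5 | benzyl 3-(trimethylsilyloxy)-5,6-dihydropyridine-1(2H)-carboxylate | C[Si](C)(C)OC1=CCCN(C1)C(=O)OCc1ccccc1
F7 | step 5 | benzyl 4-bromo-3-oxopiperidine-1-carboxylate (racemic) | O=C(OCc1ccccc1)N1CCC(Br)C(=O)C1
F8 | step 10 | (4aS,9aR)-N2-methyl pentacycle 3'-carbaldehyde | COc1cc2c(c3c(C=O)c[nH]c13)[C@@]13CN(C)CC[C@]1(O2)c1ccccc1N3
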